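- The question for this flask is how X and G divide at 40 min and at 15 d, so the share s = c(X)/(c(X)+c(G)) is followed through the noon run, which is the same flask up to 40.0 h.

- noon: J 0.51 M; Z 1.02 M; the very flask that is asked about, followed so far
- flask: J 0.51 M; Z 1.02 M; time 15 d

noon run (percent of the J charged)

| time / h | X / % | G / % | J / % |
|---|---|---|---|
| 3.00 | 1.6 | 10.4 | 76.3 |
| 6.00 | 1.3 | 18.2 | 59.9 |
| 10.0 | 7.5 | 19.9 | 43.6 |
| 15.0 | 9.7 | 24.9 | 32.9 |
| 25.0 | 15.3 | 32.1 | 17.9 |
| 40.0 | 17.5 | 32.9 | 13.1 |

(standard deviation of a reading: 1 percentage point)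

* share of X in X plus G at 40 min
* share of X in X plus G at 15 d
* which of X and G there is more of at 15 d

- the analysis behind the earlier runs scatters by 1 percentage point, standard deviation

- Earliest rung: X is only starting, so s is taken to grow in proportion to time. The noon reading at 3.00 h, scaled down to 40 min, gives roughly 2.96%, a rough figure because that X reading is close to its scatter of 1 percentage point.
- Next rung: in the noon run J falls with a read half-life of about 10.5 h, so 15 d holds 34.3 of them at that pace.
- Next rung: in the noon run s reads 27.4% at 10.0 h, 32.3% at 25.0 h and 34.7% at 40.0 h. Two equal intervals gain 4.9 points and then 2.4 points, so the gain shrinks, and the gap to a plateau has a read half-life of 14.9 h.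
- Last rung: summing the shrinking gains gives the ceiling share, the value at which this reckoning has s level off, read as 37.1%, uncertain by the scatter of the readings. From 40.0 h to 15 d the gap passes 21.5 half-lives, so this reckoning puts s at the ceiling at 15 d, below an even split, with G ahead.
- The forecast gives 1.5% at 40 min and 58% at 15 d, with X ahead, holding that “the intermediate should be drained” by then. This differs from the ceiling share.
- The flask gives 1.96% at 40 min and 36.7% at 15 d, with G ahead at 39.7% against 23.0% of X.

    J + Z → G (k = 8.10 × 10⁻⁴ L mol⁻¹ min⁻¹)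
    J + Z → D (k = 4.80 × 10⁻⁴ L mol⁻¹ min⁻¹)
    Z + D ⇌ L (K = 5.80 L mol⁻¹, k = 3.20 × 10⁻⁵ L mol⁻¹ min⁻¹)
    G ⇌ X (K = 0.580, k = 0.00100 min⁻¹)
    J ⇌ E (K = 0.370, k = 3.80 × 10⁻⁴ min⁻¹)

- G and X form a two-way pair: with the back reaction of X to G struck out, this flask reaches >99.9% at 15 d and X takes the lead. The ceiling share applied to this flask's X plus G gives 23.3% of X. The neighbour flask charged with 0.26 M of Z ends with 0.286% of its Z and 36.0% of its J left; there the ceiling share of its X plus G gives 11.8% of X, and that flask holds 11.7%.

(The runs were computed with made-up constants.)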